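# Synthesis plan for CNP0148956.1 via a Rauhut–Currier cyclisation on a butenolide tether

## The problem

The target is a 2-alkyl-4-methoxycyclohexane-1,3-dione (ring A, drawn as its enol) joined through a single CH2 group to C1' of a cyclopentene (ring B). C5' of ring B is a methyl carbinol whose hydroxyl is cis to the CH2 link, and the alkene carbon C2' carries a (2Z)-6-methylhepta-2,5-dien-2-yl chain. There are three stereocentres. C1' (R) and C5' (S) are neighbours, so one can set the other. C4 of ring A (S) lies beyond the dione and the link and can neither steer nor be steered by ring B. The two halves therefore need separate sources of chirality and must be joined as single enantiomers. The side-chain alkene has the ring cis to the chain CH2, the less stable arrangement, so it must come from a stereospecific reaction. It is conjugated to the ring alkene and its cis CH2 is doubly allylic, which argues against acid and heat late in the route (ionisation, 1,5-hydrogen shift). The free dione is acidic, O-alkylates readily and can cyclodehydrate with the cis tertiary hydroxyl to a pyran; the methoxy carbon is next to a carbonyl and can epimerise. The dione should therefore appear last. The enabling feature is that C2' can carry an acyl group in place of the side chain, while the link CH2, ring A carbon C2 and the cis oxygen on C5' can be closed on paper to a γ-lactone. The C1'–C2' bond then joins the α-carbon of an enone to the β-carbon of a butenolide, which is exactly the bond a Rauhut–Currier cyclisation forms.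

## Retrosynthesis

**Ring A (33 ⇒ 32 ⇒ 31).** The tertiary hydroxyl of target 33 is masked as its triethylsilyl ether 32, and the bond between C2 and the enol carbon C3 of ring A is cut. This opens the dione to the δ-keto ester 31. The cut is placed so that the methoxy carbon is α to the ester and not to the ketone, because a stereocentre beside a ketone would enolise in competition with the productive position. The forward Dieckmann closure needs only that the ketone enolate on the ring B side reaches the ester; every other enolate would have to close a four-membered ring.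

**Joining the halves (31 ⇒ 24 + 29).** The bond between the ring A CH2 (C2) and the ketone carbon is cut, giving the primary iodide 24 and the thioester 29. A Fukuyama coupling is preferred to an organolithium or Grignard acylation because the methyl ester and the α-methoxy stereocentre of 29 must survive. C-alkylation of a preformed dione is ruled out because the arm of 24 already contains C2. Thioester 29 is reached in four steps from L-glutamic acid 5-benzyl ester 25 through 26, 27 and 28; the benzyl ester keeps the two carboxyl groups distinct throughout.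

**Side-chain terminus (24 ⇒ 23 ⇒ 22 ⇒ 20 + 21).** The iodide goes back through alcohol 23 to the bis-silyl ether 22. In 22 the CH2–CH bond of the skipped diene is cut to give the Z allylic bromide 20 and the alkenyl Grignard reagent 21. The γ-carbon of 20 is fully substituted, so direct substitution with retained geometry is expected. Bromide 20 comes from alcohol 18 and ester 17.

**Z alkene (17 ⇒ 16 ⇒ 14 ⇒ 13 ⇒ 12).** The C–CH3 bond of the side chain is cut: syn addition of a methylcuprate to ynoate 16 fixes the ring cis to the ester by mechanism. Direct olefination of a methyl ketone would give mixtures favouring the wrong isomer. Ynoate 16 comes from alkyne 14 by carboxylation, and 14 from lactone 12 by reduction to diol 13 and double silylation.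

**Alkyne from acetyl (12 ⇒ 10).** The ethynyl group is traced to the acetyl group of 10. The carbonyl carbon becomes the chain carbon on the ring and the methyl becomes the future =CH. This costs one step and links the cyclisation product to the cuprate chemistry.

**Ring B (10 ⇒ 9).** The bond between the ring-fusion CH and the acetyl-bearing alkene carbon is cut. The precursor is the monocyclic butenolide 9, which has one stereocentre and no ring B. The forward reaction has to activate the enone in preference to the butenolide and give the cis-fused bicycle; the quaternary carbon enforces the latter.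

**Precursor (9 ⇒ 7 + 8 ⇒ 4 + 5 ⇒ 3 ⇒ 1 + 2).** Cross-metathesis disconnects 9 into allyl butenolide 7 and methyl vinyl ketone 8. Z-olefination with lactonisation takes 7 back to hydroxy aldehyde 4 and phosphonate 5. Aldehyde 4 comes from diol 3, and 3 from opening (R)-2-methylglycidol 1 with vinylmagnesium bromide 2. The quaternary stereocentre is bought, not made.

## Roads not taken

**Alternative 1:** Three bonds are cut at once: ring A C2–CH2, CH2–C1' and enol oxygen–C5'. The target is first closed on paper to its cyclic vinylogous ester, and that dihydropyran is split in a retro-oxa-Diels–Alder sense. Forward, the methoxy dione A2 condenses with a one-carbon aldehyde to the 2-methylene dione A4, whose 1-oxadiene adds across the trisubstituted alkene of silyloxycyclopentene A3 to give the cis-fused tricycle A1.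
- Merits: ring A arrives intact with its stereocentre, both ring B stereocentres and three skeletal bonds form in one flask, and no Dieckmann step is needed. The side chain could later be attached as a preformed Z-alkenyl metal to an enol triflate at the silyloxy carbon, so the Z alkene would be made on a small fragment.
- Weak points: the alkene of A3 is neither electron-rich nor strained, so the inverse-demand cycloaddition is slow and A4 can divert to bis-dione adducts. Facial control rests only on the allylic silyloxy group of A3. The final operation must open the pyran of an A1-type intermediate against the natural tendency of the hydroxy dione to close.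
- Comparison: this road is shorter and more convergent, and in step count it is better. The chosen plan sets against it a purchased quaternary centre, a ring fusion that can only be cis, a ring closure between two activated acceptors, and no pyran to open at the end.

**Alternative 2:** The C1'–C5' bond of ring B is cut together with the acyl–oxygen bond of a β-lactone in which the link carbon is at the acid oxidation level. Forward, keto acid A6 is activated as an acyl ammonium species by a chiral Lewis base; its enolate adds to the methyl ketone and the tertiary alkoxide closes the cis-fused β-lactone A5.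
- Merits: both ring B stereocentres are set under catalyst control. The lactone carbonyl is the link carbon itself, so after reduction to the aldehyde it could be joined to dione A2 by reductive alkylation. That endgame is shorter than organozinc coupling plus Dieckmann, and here this road is better.
- Weak points: A6 carries its own stereocentre, which must match the catalyst or be carried as a mixture. Ring B emerges saturated, so the alkene and the side chain need deprotection, oxidation, regioselective enol triflate formation and cross-coupling. The β-lactone is strained and prone to decarboxylation and ring opening, and methyl ketones are demanding acceptors in this aldol-lactonisation.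
- Comparison: the chosen plan answers with a ring closure that leaves the ring alkene and an acyl handle exactly on C2', a robust γ-lactone, and absolute configuration that does not depend on a catalyst–substrate match.

**Alternative 3:** Only the ring A C2–C3 bond is cut; the open-chain δ-keto ester A8 closes by Dieckmann condensation to the silyl ether A7.
- Merits: the dione appears last, the methoxy stereocentre comes from glutamic acid, and the closure is regiochemically unambiguous.
- Weak points: taken as the central idea it does not say how ring B, with its cis CH/C–O pair, its alkene and the Z side chain, is obtained. A8 still has to be assembled by a ketone synthesis.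
- Comparison: the chosen plan uses this very closure as its endgame (A7 is 32, A8 is 31), so for ring A the two are equal. The chosen plan adds a defined, stereocontrolled construction of ring B.

Key step: step 5

Assumption: the dione tautomers of 32 and 33 interconvert freely, so the enol is written as in the target without a step for tautomer control; L-glutamic acid is taken as its commercial 5-benzyl ester 25.

## Route

Step 1
Reactants: 1 (R)-2-methylglycidol; 2 vinylmagnesium bromide
Product: 3 (2S)-2-methylpent-4-ene-1,2-diol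
Conditions: 2 (3 equiv), CuI (10 mol%), THF, −30 to 0 °C; aq NH4Cl
Reagents that add atoms: none
Why: Copper-catalysed Grignard opening of a 2,2-disubstituted epoxide at its unhindered CH2 terminus; the quaternary carbon is not attacked, so its configuration is carried over (the descriptor changes only because the CIP ranking of the two CH2 groups changes), and Payne equilibration of the alkoxide is degenerate for this substrate.

Step 2
Reactants: 3 (2S)-2-methylpent-4-ene-1,2-diol
Product: 4 (2S)-2-hydroxy-2-methylpent-4-enal
Conditions: SO3·pyridine, DMSO, i-Pr2NEt, CH2Cl2, 0 °C; used crude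
Reagents that add atoms: none
Why: Parikh–Doering oxidation takes the primary alcohol to the aldehyde, leaves the tertiary alcohol alone and does not cleave the glycol; the aldehyde has no α-hydrogen, so the stereocentre cannot epimerise.

Step 3
Reactants: 4 (2S)-2-hydroxy-2-methylpent-4-enal; 5 methyl 2-[bis(2,2,2-trifluoroethoxy)phosphoryl]acetate
Product: 7 (5S)-5-methyl-5-(prop-2-en-1-yl)furan-2(5H)-one, via methyl (2Z,4S)-4-hydroxy-4-methylhepta-2,6-dienoate 6 (not isolated)
Conditions: 5, KN(SiMe3)2, 18-crown-6, THF, −78 °C; then TsOH (cat.), CH2Cl2, rt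
Reagents that add atoms: none
Why: Still–Gennari olefination gives the Z enoate, whose γ-hydroxyl is held beside the ester and lactonises to the butenolide; the quaternary stereocentre is untouched.

Step 4
Reactants: 7 (5S)-5-methyl-5-(prop-2-en-1-yl)furan-2(5H)-one; 8 methyl vinyl ketone
Product: 9 (5S)-5-methyl-5-[(2E)-4-oxopent-2-en-1-yl]furan-2(5H)-one
Conditions: 8 (4 equiv), second-generation Grubbs catalyst (H2IMes)(PCy3)Cl2Ru=CHPh (5 mol%), CH2Cl2, 40 °C
Reagents that add atoms: none
Why: Olefin cross-metathesis of a terminal alkene with an electron-poor vinyl ketone is selective for the cross product and the E enone; the endocyclic, conjugated butenolide alkene next to the quaternary carbon does not take part.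

Step 5
Reactants: 9 (5S)-5-methyl-5-[(2E)-4-oxopent-2-en-1-yl]furan-2(5H)-one
Product: 10 (3aR,6aS)-4-acetyl-6a-methyl-3,3a,6,6a-tetrahydro-2H-cyclopenta[b]furan-2-one, also named (1S,5R)-6-acetyl-1-methyl-2-oxabicyclo[3.3.0]oct-6-en-3-one
Conditions: PMe3 (20 mol%), t-AmOH (0.05 M), rt, degassed
Reagents that add atoms: none
Why: This is an intramolecular Rauhut–Currier reaction, the phosphine-catalysed cycloisomerisation of a tethered enone and enoate to a cyclopentene. PMe3 adds reversibly to the β-carbon of the enone, and the α-carbon of the phosphonium enolate attacks the β-carbon of the butenolide. Proton transfer through the alcohol solvent and β-elimination of PMe3 then release the catalyst and leave the alkene between the acetyl-bearing carbon and the former enone β-carbon. Ring B closes by a 5-exo-trig Michael addition. The one new stereocentre, the ring-fusion CH, is set by the quaternary carbon: tether and lactone oxygen sit on the same atom, so only the cis-fused bicycle can form and the lactone CH2 ends up cis to the tertiary oxygen. The step needs activation of the enone and not of the butenolide; the enone is the more electrophilic and less hindered acceptor. Phosphine addition to the butenolide could only lead to a bridged bicyclo[2.2.1] adduct that cannot lose the phosphine without forming a bridgehead alkene, so that path reverts. No base is added, because 10 is a δ-acyloxy enone that could lose its carboxylate by vinylogous elimination.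

Step 6
Reactants: 10 (3aR,6aS)-4-acetyl-6a-methyl-3,3a,6,6a-tetrahydro-2H-cyclopenta[b]furan-2-one
Product: 12 (3aR,6aS)-4-ethynyl-6a-methyl-3,3a,6,6a-tetrahydro-2H-cyclopenta[b]furan-2-one, via enol diethyl phosphate 11 (not isolated)
Conditions: LiN(i-Pr)2 (1.05 equiv), THF, −78 °C; ClP(O)(OEt)2; LiN(i-Pr)2 (3.2 equiv), −78 °C to rt; aq NH4Cl
Reagents that add atoms: diethyl chlorophosphate, CCOP(=O)(Cl)OCC (its atoms stay in 11 only)
Why: One-pot enol phosphate formation and elimination, the standard conversion of a methyl ketone (including enones) into a terminal alkyne; the enone is deprotonated kinetically at the methyl group, the lactone is only enolised by the excess base and returns on quench, and no stereocentre is involved.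

Step 7
Reactants: 12 (3aR,6aS)-4-ethynyl-6a-methyl-3,3a,6,6a-tetrahydro-2H-cyclopenta[b]furan-2-one
Product: 13 (1S,2R)-3-ethynyl-2-(2-hydroxyethyl)-1-methylcyclopent-3-en-1-ol
Conditions: LiAlH4, THF, 0 °C; H2O, aq NaOH
Reagents that add atoms: none
Why: Hydride reduction of the γ-lactone to the 1,4-diol; the conjugated enyne is inert to LiAlH4 at 0 °C because neither hydroxyl is propargylic.

Step 8
Reactants: 13 (1S,2R)-3-ethynyl-2-(2-hydroxyethyl)-1-methylcyclopent-3-en-1-ol
Product: 14 triethyl({(1S,2R)-3-ethynyl-1-methyl-2-[2-(triethylsilyloxy)ethyl]cyclopent-3-en-1-yl}oxy)silane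
Conditions: Et3SiOTf (2.5 equiv), 2,6-lutidine, CH2Cl2, −78 to 0 °C
Reagents that add atoms: triethylsilyl trifluoromethanesulfonate, CC[Si](CC)(CC)OS(=O)(=O)C(F)(F)F
Why: Silyl triflate silylation protects the primary and the hindered tertiary hydroxyl in one operation; the tertiary ether stays to the end and the primary one can later be removed selectively.

Step 9
Reactants: 14 triethyl({(1S,2R)-3-ethynyl-1-methyl-2-[2-(triethylsilyloxy)ethyl]cyclopent-3-en-1-yl}oxy)silane
Product: 16 methyl 3-{(4S,5R)-4-methyl-4-(triethylsilyloxy)-5-[2-(triethylsilyloxy)ethyl]cyclopent-1-en-1-yl}prop-2-ynoate, via lithium acetylide 15 (not isolated)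
Conditions: n-BuLi, THF, −78 °C; ClCO2Me, −78 to 0 °C
Reagents that add atoms: n-butyllithium, [Li]CCCC (lithium stays in 15 only); methyl chloroformate, COC(=O)Cl
Why: Deprotonation of the terminal alkyne and C-acylation of the acetylide with a chloroformate, the standard route to alk-2-ynoates.

Step 10
Reactants: 16 methyl 3-{(4S,5R)-4-methyl-4-(triethylsilyloxy)-5-[2-(triethylsilyloxy)ethyl]cyclopent-1-en-1-yl}prop-2-ynoate
Product: 17 methyl (2Z)-3-{(4S,5R)-4-methyl-4-(triethylsilyloxy)-5-[2-(triethylsilyloxy)ethyl]cyclopent-1-en-1-yl}but-2-enoate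
Conditions: Me2CuLi (from CuI and MeLi, 1.5 equiv), THF, −78 °C; MeOH at −78 °C, then aq NH4Cl
Reagents that add atoms: lithium dimethylcuprate, [Li+].C[Cu-]C
Why: Conjugate addition of a Gilman cuprate to an alk-2-ynoate is a syn carbocupration; protonation at −78 °C with retention puts the new methyl cis to hydrogen and hence the ring cis to the ester, which is the Z geometry the target needs.

Step 11
Reactants: 17 methyl (2Z)-3-{(4S,5R)-4-methyl-4-(triethylsilyloxy)-5-[2-(triethylsilyloxy)ethyl]cyclopent-1-en-1-yl}but-2-enoate
Product: 18 (2Z)-3-{(4S,5R)-4-methyl-4-(triethylsilyloxy)-5-[2-(triethylsilyloxy)ethyl]cyclopent-1-en-1-yl}but-2-en-1-ol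
Conditions: i-Bu2AlH (2.5 equiv), CH2Cl2, −78 °C; aq potassium sodium tartrate
Reagents that add atoms: none
Why: 1,2-Reduction of the conjugated ester with i-Bu2AlH gives the allylic alcohol without touching alkene geometry or silyl ethers.

Step 12
Reactants: 18 (2Z)-3-{(4S,5R)-4-methyl-4-(triethylsilyloxy)-5-[2-(triethylsilyloxy)ethyl]cyclopent-1-en-1-yl}but-2-en-1-ol
Product: 20 triethyl({(1S,2R)-3-[(2Z)-4-bromobut-2-en-2-yl]-1-methyl-2-[2-(triethylsilyloxy)ethyl]cyclopent-3-en-1-yl}oxy)silane, via allylic methanesulfonate 19 (not isolated)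
Conditions: MsCl, Et3N, CH2Cl2, −30 °C; LiBr, THF, −30 to 0 °C; used at once
Reagents that add atoms: methanesulfonyl chloride, CS(=O)(=O)Cl (its atoms stay in 19 only); lithium bromide, [Li+].[Br-]
Why: Mesylation and SN2 displacement by bromide under non-acidic conditions convert a primary allylic alcohol into the bromide without allylic transposition or Z-to-E isomerisation.

Step 13
Reactants: 20 triethyl({(1S,2R)-3-[(2Z)-4-bromobut-2-en-2-yl]-1-methyl-2-[2-(triethylsilyloxy)ethyl]cyclopent-3-en-1-yl}oxy)silane; 21 (2-methylprop-1-en-1-yl)magnesium bromide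
Product: 22 triethyl({(1S,2R)-1-methyl-3-[(2Z)-6-methylhepta-2,5-dien-2-yl]-2-[2-(triethylsilyloxy)ethyl]cyclopent-3-en-1-yl}oxy)silane
Conditions: 21 (2 equiv), CuI (10 mol%), THF, −40 to 0 °C
Reagents that add atoms: none
Why: Copper-catalysed coupling of an alkenyl Grignard reagent with a primary allylic bromide; attack at the γ-carbon would create a quaternary centre beside the ring, so direct (SN2) substitution with retention of the Z alkene is expected and gives the skipped diene.

Step 14
Reactants: 22 triethyl({(1S,2R)-1-methyl-3-[(2Z)-6-methylhepta-2,5-dien-2-yl]-2-[2-(triethylsilyloxy)ethyl]cyclopent-3-en-1-yl}oxy)silane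
Product: 23 2-{(1R,5S)-5-methyl-2-[(2Z)-6-methylhepta-2,5-dien-2-yl]-5-(triethylsilyloxy)cyclopent-2-en-1-yl}ethan-1-ol
Conditions: pyridinium p-toluenesulfonate (10 mol%), MeOH–CH2Cl2, 0 °C
Reagents that add atoms: none
Why: Mild acid-catalysed methanolysis cleaves the unhindered primary triethylsilyl ether much faster than the tertiary one.

Step 15
Reactants: 23 2-{(1R,5S)-5-methyl-2-[(2Z)-6-methylhepta-2,5-dien-2-yl]-5-(triethylsilyloxy)cyclopent-2-en-1-yl}ethan-1-ol
Product: 24 triethyl({(1S,2R)-2-(2-iodoethyl)-1-methyl-3-[(2Z)-6-methylhepta-2,5-dien-2-yl]cyclopent-3-en-1-yl}oxy)silane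
Conditions: I2, PPh3, imidazole, CH2Cl2, 0 °C
Reagents that add atoms: iodine, [I][I]
Why: Appel-type iodination of a primary alcohol; the silylated tertiary oxygen cannot close a tetrahydrofuran onto the activated carbon.

Step 16
Reactants: 25 L-glutamic acid 5-benzyl ester
Product: 26 (2S)-5-(benzyloxy)-2-hydroxy-5-oxopentanoic acid
Conditions: NaNO2, aq H2SO4 (1 M), 0 °C to rt
Reagents that add atoms: water, O
Why: Diazotisation of an α-amino acid proceeds with net retention (double inversion through the α-lactone), so the S configuration of glutamic acid is kept at the carbinol.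

Step 17
Reactants: 26 (2S)-5-(benzyloxy)-2-hydroxy-5-oxopentanoic acid
Product: 27 5-benzyl 1-methyl (2S)-2-methoxypentanedioate
Conditions: MeI (excess), Ag2O, MeCN, rt, dark
Reagents that add atoms: iodomethane, CI
Why: Purdie methylation with Ag2O converts the acid into the methyl ester and the α-hydroxyl into the methyl ether under non-basic conditions that do not epimerise the α-carbon.

Step 18
Reactants: 27 5-benzyl 1-methyl (2S)-2-methoxypentanedioate
Product: 28 (4S)-4,5-dimethoxy-5-oxopentanoic acid
Conditions: H2 (1 atm), Pd/C, EtOAc, rt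
Reagents that add atoms: none
Why: Hydrogenolysis removes only the benzyl ester and frees the carboxyl group remote from the stereocentre.

Step 19
Reactants: 28 (4S)-4,5-dimethoxy-5-oxopentanoic acid
Product: 29 methyl (2S)-5-(ethylsulfanyl)-2-methoxy-5-oxopentanoate
Conditions: EtSH, EDC·HCl, DMAP (cat.), CH2Cl2, 0 °C to rt
Reagents that add atoms: ethanethiol, CCS
Why: Steglich-type carbodiimide thioesterification of the free acid.

Step 20
Reactants: 24 triethyl({(1S,2R)-2-(2-iodoethyl)-1-methyl-3-[(2Z)-6-methylhepta-2,5-dien-2-yl]cyclopent-3-en-1-yl}oxy)silane; 29 methyl (2S)-5-(ethylsulfanyl)-2-methoxy-5-oxopentanoate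
Product: 31 methyl (2S)-2-methoxy-7-{(1R,5S)-5-methyl-2-[(2Z)-6-methylhepta-2,5-dien-2-yl]-5-(triethylsilyloxy)cyclopent-2-en-1-yl}-5-oxoheptanoate, via alkylzinc iodide 30 (not isolated)
Conditions: Zn dust (activated with BrCH2CH2Br and Me3SiCl), THF, 40 °C; then 29 (1.3 equiv), PdCl2(PPh3)2 (5 mol%), toluene, rt
Reagents that add atoms: zinc, [Zn] (stays in 30 only)
Why: Fukuyama coupling: zinc insertion into the primary iodide and palladium-catalysed acylation of the alkylzinc by the thioester give the ketone; the methyl ester, silyl ether, alkenes and α-methoxy stereocentre are tolerated under these neutral conditions.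

Step 21
Reactants: 31 methyl (2S)-2-methoxy-7-{(1R,5S)-5-methyl-2-[(2Z)-6-methylhepta-2,5-dien-2-yl]-5-(triethylsilyloxy)cyclopent-2-en-1-yl}-5-oxoheptanoate
Product: 32 (4S)-3-hydroxy-4-methoxy-2-({(1R,5S)-5-methyl-2-[(2Z)-6-methylhepta-2,5-dien-2-yl]-5-(triethylsilyloxy)cyclopent-2-en-1-yl}methyl)cyclohex-2-en-1-one
Conditions: KOt-Bu (2.5 equiv), THF, 0 °C to rt; cold aq KHSO4 to pH 4
Reagents that add atoms: none
Why: Dieckmann condensation: only the ketone enolate on the ring B side can reach the ester through a six-membered transition state, and the product is withdrawn as its stabilised dione enolate; the methoxy carbon is α only to the ester before closure and lies beside a delocalised enolate afterwards, so it should keep its configuration.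

Step 22
Reactants: 32 (4S)-3-hydroxy-4-methoxy-2-({(1R,5S)-5-methyl-2-[(2Z)-6-methylhepta-2,5-dien-2-yl]-5-(triethylsilyloxy)cyclopent-2-en-1-yl}methyl)cyclohex-2-en-1-one
Product: 33 (4S)-3-hydroxy-2-({(1R,5S)-5-hydroxy-5-methyl-2-[(2Z)-6-methylhepta-2,5-dien-2-yl]cyclopent-2-en-1-yl}methyl)-4-methoxycyclohex-2-en-1-one
Conditions: HF·pyridine, pyridine, THF, 0 °C
Reagents that add atoms: none
Why: Fluoride cleavage of the tertiary triethylsilyl ether under pyridine-buffered conditions chosen to avoid acid-catalysed cyclodehydration of the carbinol onto the dione.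

## Compound list

1 | (R)-2-methylglycidol, [(2R)-2-methyloxiran-2-yl]methanol | C[C@@]1(CO)CO1 | starting material
2 | vinylmagnesium bromide | C=C[Mg]Br | starting material
3 | (2S)-2-methylpent-4-ene-1,2-diol | C[C@@](O)(CO)CC=C | intermediate
4 | (2S)-2-hydroxy-2-methylpent-4-enal | C[C@@](O)(C=O)CC=C | intermediate
5 | methyl 2-[bis(2,2,2-trifluoroethoxy)phosphoryl]acetate | COC(=O)CP(=O)(OCC(F)(F)F)OCC(F)(F)F | starting material
6 | methyl (2Z,4S)-4-hydroxy-4-methylhepta-2,6-dienoate | C[C@@](O)(/C=C\C(=O)OC)CC=C | intermediate (not isolated)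
7 | (5S)-5-methyl-5-(prop-2-en-1-yl)furan-2(5H)-one | O=C1C=C[C@](C)(CC=C)O1 | intermediate
8 | methyl vinyl ketone | CC(=O)C=C | starting material
9 | (5S)-5-methyl-5-[(2E)-4-oxopent-2-en-1-yl]furan-2(5H)-one | O=C1C=C[C@](C)(C/C=C/C(C)=O)O1 | intermediate
10 | (3aR,6aS)-4-acetyl-6a-methyl-3,3a,6,6a-tetrahydro-2H-cyclopenta[b]furan-2-one | O=C1C[C@@H]2C(C(C)=O)=CC[C@]2(C)O1 | intermediate
11 | diethyl 1-[(3aR,6aS)-6a-methyl-2-oxo-3,3a,6,6a-tetrahydro-2H-cyclopenta[b]furan-4-yl]ethenyl phosphate | O=C1C[C@@H]2C(C(=C)OP(=O)(OCC)OCC)=CC[C@]2(C)O1 | intermediate (not isolated)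
12 | (3aR,6aS)-4-ethynyl-6a-methyl-3,3a,6,6a-tetrahydro-2H-cyclopenta[b]furan-2-one | O=C1C[C@@H]2C(C#C)=CC[C@]2(C)O1 | intermediate
13 | (1S,2R)-3-ethynyl-2-(2-hydroxyethyl)-1-methylcyclopent-3-en-1-ol | OCC[C@@H]1C(C#C)=CC[C@]1(C)O | intermediate
14 | triethyl({(1S,2R)-3-ethynyl-1-methyl-2-[2-(triethylsilyloxy)ethyl]cyclopent-3-en-1-yl}oxy)silane | CC[Si](CC)(CC)OCC[C@@H]1C(C#C)=CC[C@]1(C)O[Si](CC)(CC)CC | intermediate
15 | lithium acetylide of 14 | CC[Si](CC)(CC)OCC[C@@H]1C(C#C[Li])=CC[C@]1(C)O[Si](CC)(CC)CC | intermediate (not isolated)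
16 | methyl 3-{(4S,5R)-4-methyl-4-(triethylsilyloxy)-5-[2-(triethylsilyloxy)ethyl]cyclopent-1-en-1-yl}prop-2-ynoate | CC[Si](CC)(CC)OCC[C@@H]1C(C#CC(=O)OC)=CC[C@]1(C)O[Si](CC)(CC)CC | intermediate
17 | methyl (2Z)-3-{(4S,5R)-4-methyl-4-(triethylsilyloxy)-5-[2-(triethylsilyloxy)ethyl]cyclopent-1-en-1-yl}but-2-enoate | CC[Si](CC)(CC)OCC[C@@H]1C(/C(C)=C\C(=O)OC)=CC[C@]1(C)O[Si](CC)(CC)CC | intermediate
18 | (2Z)-3-{(4S,5R)-4-methyl-4-(triethylsilyloxy)-5-[2-(triethylsilyloxy)ethyl]cyclopent-1-en-1-yl}but-2-en-1-ol | CC[Si](CC)(CC)OCC[C@@H]1C(/C(C)=C\CO)=CC[C@]1(C)O[Si](CC)(CC)CC | intermediate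
19 | methanesulfonate of 18 | CC[Si](CC)(CC)OCC[C@@H]1C(/C(C)=C\COS(C)(=O)=O)=CC[C@]1(C)O[Si](CC)(CC)CC | intermediate (not isolated)
20 | triethyl({(1S,2R)-3-[(2Z)-4-bromobut-2-en-2-yl]-1-methyl-2-[2-(triethylsilyloxy)ethyl]cyclopent-3-en-1-yl}oxy)silane | CC[Si](CC)(CC)OCC[C@@H]1C(/C(C)=C\CBr)=CC[C@]1(C)O[Si](CC)(CC)CC | intermediate
21 | (2-methylprop-1-en-1-yl)magnesium bromide | CC(C)=C[Mg]Br | starting material
22 | triethyl({(1S,2R)-1-methyl-3-[(2Z)-6-methylhepta-2,5-dien-2-yl]-2-[2-(triethylsilyloxy)ethyl]cyclopent-3-en-1-yl}oxy)silane | CC[Si](CC)(CC)OCC[C@@H]1C(/C(C)=C\CC=C(C)C)=CC[C@]1(C)O[Si](CC)(CC)CC | intermediate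
23 | 2-{(1R,5S)-5-methyl-2-[(2Z)-6-methylhepta-2,5-dien-2-yl]-5-(triethylsilyloxy)cyclopent-2-en-1-yl}ethan-1-ol | OCC[C@@H]1C(/C(C)=C\CC=C(C)C)=CC[C@]1(C)O[Si](CC)(CC)CC | intermediate
24 | triethyl({(1S,2R)-2-(2-iodoethyl)-1-methyl-3-[(2Z)-6-methylhepta-2,5-dien-2-yl]cyclopent-3-en-1-yl}oxy)silane | ICC[C@@H]1C(/C(C)=C\CC=C(C)C)=CC[C@]1(C)O[Si](CC)(CC)CC | intermediate
25 | L-glutamic acid 5-benzyl ester | N[C@@H](CCC(=O)OCc1ccccc1)C(=O)O | starting material
26 | (2S)-5-(benzyloxy)-2-hydroxy-5-oxopentanoic acid | O[C@@H](CCC(=O)OCc1ccccc1)C(=O)O | intermediate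
27 | 5-benzyl 1-methyl (2S)-2-methoxypentanedioate | CO[C@@H](CCC(=O)OCc1ccccc1)C(=O)OC | intermediate
28 | (4S)-4,5-dimethoxy-5-oxopentanoic acid | CO[C@@H](CCC(=O)O)C(=O)OC | intermediate
29 | methyl (2S)-5-(ethylsulfanyl)-2-methoxy-5-oxopentanoate | CO[C@@H](CCC(=O)SCC)C(=O)OC | intermediate
30 | iodo(2-{(1R,5S)-5-methyl-2-[(2Z)-6-methylhepta-2,5-dien-2-yl]-5-(triethylsilyloxy)cyclopent-2-en-1-yl}ethyl)zinc | I[Zn]CC[C@@H]1C(/C(C)=C\CC=C(C)C)=CC[C@]1(C)O[Si](CC)(CC)CC | intermediate (not isolated)
31 | methyl (2S)-2-methoxy-7-{(1R,5S)-5-methyl-2-[(2Z)-6-methylhepta-2,5-dien-2-yl]-5-(triethylsilyloxy)cyclopent-2-en-1-yl}-5-oxoheptanoate | COC(=O)[C@@H](OC)CCC(=O)CC[C@@H]1C(/C(C)=C\CC=C(C)C)=CC[C@]1(C)O[Si](CC)(CC)CC | intermediate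
32 | (4S)-3-hydroxy-4-methoxy-2-({(1R,5S)-5-methyl-2-[(2Z)-6-methylhepta-2,5-dien-2-yl]-5-(triethylsilyloxy)cyclopent-2-en-1-yl}methyl)cyclohex-2-en-1-one | CO[C@H]1CCC(=O)C(C[C@@H]2C(/C(C)=C\CC=C(C)C)=CC[C@]2(C)O[Si](CC)(CC)CC)=C1O | intermediate
33 | (4S)-3-hydroxy-2-({(1R,5S)-5-hydroxy-5-methyl-2-[(2Z)-6-methylhepta-2,5-dien-2-yl]cyclopent-2-en-1-yl}methyl)-4-methoxycyclohex-2-en-1-one | CO[C@H]1CCC(=O)C(C[C@@H]2C(/C(C)=C\CC=C(C)C)=CC[C@]2(C)O)=C1O | target

## Step count and least certain steps

Total: 22 steps. Longest linear sequence: 18 steps (steps 1–15 and 20–22); the thioester branch (steps 16–19) is four steps.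

**Step 5 (key step).** Ring closure may be slow because the butenolide β-carbon lies beside a quaternary centre. That would let intermolecular oligomerisation of the enone compete, and once product has formed, the alkoxide generated in the medium could deprotonate the ring CH2 γ to the ketone and expel the lactone carboxylate. Fallback from 9, returning at 10: lithium thiophenolate (PhSLi, 0.2 equiv) with PhSH (1.2 equiv) in THF at −78 to 0 °C adds to the enone, and the enolate closes onto the butenolide to give (3aR,6aS)-4-acetyl-6a-methyl-5-(phenylsulfanyl)hexahydro-2H-cyclopenta[b]furan-2-one F1 as a mixture of epimers at C4 and C5. Oxidation with mCPBA (1 equiv, CH2Cl2, −78 °C) gives the sulfoxide (3aR,6aS)-4-acetyl-6a-methyl-5-(phenylsulfinyl)hexahydro-2H-cyclopenta[b]furan-2-one F2, which on gentle warming in toluene eliminates towards the acidic C4–H and gives 10.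

**Step 6.** The ketone enolate or the excess amide base may attack or over-enolise the lactone (intramolecular Claisen-type acylation through a bridged transition state), or γ-deprotonation may trigger loss of the carboxylate. Fallback from 10, returning at 14, removes the lactone before any strong base is used. LiAlH4 reduces ketone and lactone to (1S,2R)-2-(2-hydroxyethyl)-3-(1-hydroxyethyl)-1-methylcyclopent-3-en-1-ol F3 (both carbinol epimers). MnO2 in CH2Cl2 reoxidises only the allylic alcohol to 1-[(4S,5R)-4-hydroxy-5-(2-hydroxyethyl)-4-methylcyclopent-1-en-1-yl]ethan-1-one F4. Et3SiOTf and 2,6-lutidine at −78 °C give 1-{(4S,5R)-4-methyl-4-(triethylsilyloxy)-5-[2-(triethylsilyloxy)ethyl]cyclopent-1-en-1-yl}ethan-1-one F5. The enol phosphate and elimination sequence, through the enol diethyl phosphate of F5 F6, then gives 14 directly.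

**Step 10.** Alkene geometry may erode if the alkenylcopper adduct equilibrates through its allenolate form before protonation, and some addition at the far end of the enyne is possible. Fallback from 14, returning at 18: the lithium acetylide of 14 is treated with paraformaldehyde to give 3-{(4S,5R)-4-methyl-4-(triethylsilyloxy)-5-[2-(triethylsilyloxy)ethyl]cyclopent-1-en-1-yl}prop-2-yn-1-ol F7. Alkoxide-directed, iron-catalysed syn carbomagnesiation (MeMgBr, Fe(acac)3 cat., THF, −78 to 0 °C; aqueous quench) places the methyl on the ring-side carbon and gives the Z allylic alcohol 18, bypassing steps 9–11.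

**Step 21.** The methoxy-bearing carbon may epimerise by ester enolisation before ring closure, and closure may stall while the unproductive ketone enolate is populated. Fallback from 31, returning at 32, replaces the alkoxide conditions with soft enolisation onto an activated ester. LiOH in aqueous THF at 0 °C gives (2S)-2-methoxy-7-{(1R,5S)-5-methyl-2-[(2Z)-6-methylhepta-2,5-dien-2-yl]-5-(triethylsilyloxy)cyclopent-2-en-1-yl}-5-oxoheptanoic acid F8. C6F5OH, EDC·HCl and DMAP give its pentafluorophenyl ester F9. MgBr2·OEt2 and i-Pr2NEt in CH2Cl2 at rt then effect C-acylation of the magnesium enolate to 32.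

**Step 22.** During desilylation the freed tertiary alcohol may cyclodehydrate onto the dione, or the tertiary carbinol may ionise. Fallback from 31, returning at 33, reverses the order so that the dione never meets the fluoride reagent. HF·pyridine in pyridine–THF at 0 °C cleaves the silyl ether of 31 to methyl (2S)-7-{(1R,5S)-5-hydroxy-5-methyl-2-[(2Z)-6-methylhepta-2,5-dien-2-yl]cyclopent-2-en-1-yl}-2-methoxy-5-oxoheptanoate F10. Dieckmann closure with KOt-Bu (3.5 equiv, THF, 0 °C) and acidification to pH 4 then gives 33 directly.

## Further compounds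

F1 | step 5 | (3aR,6aS)-4-acetyl-6a-methyl-5-(phenylsulfanyl)hexahydro-2H-cyclopenta[b]furan-2-one (epimers at C4 and C5) | O=C1C[C@@H]2C(C(C)=O)C(Sc3ccccc3)C[C@]2(C)O1
F2 | step 5 | (3aR,6aS)-4-acetyl-6a-methyl-5-(phenylsulfinyl)hexahydro-2H-cyclopenta[b]furan-2-one (epimers at C4, C5 and sulfur) | O=C1C[C@@H]2C(C(C)=O)C(S(=O)c3ccccc3)C[C@]2(C)O1
F3 | step 6 | (1S,2R)-2-(2-hydroxyethyl)-3-(1-hydroxyethyl)-1-methylcyclopent-3-en-1-ol (both carbinol epimers) | OCC[C@@H]1C(C(C)O)=CC[C@]1(C)O
F4 | step 6 | 1-[(4S,5R)-4-hydroxy-5-(2-hydroxyethyl)-4-methylcyclopent-1-en-1-yl]ethan-1-one | OCC[C@@H]1C(C(C)=O)=CC[C@]1(C)O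
F5 | step 6 | 1-{(4S,5R)-4-methyl-4-(triethylsilyloxy)-5-[2-(triethylsilyloxy)ethyl]cyclopent-1-en-1-yl}ethan-1-one | CC[Si](CC)(CC)OCC[C@@H]1C(C(C)=O)=CC[C@]1(C)O[Si](CC)(CC)CC
F6 | step 6 | diethyl 1-{(4S,5R)-4-methyl-4-(triethylsilyloxy)-5-[2-(triethylsilyloxy)ethyl]cyclopent-1-en-1-yl}ethenyl phosphate | CC[Si](CC)(CC)OCC[C@@H]1C(C(=C)OP(=O)(OCC)OCC)=CC[C@]1(C)O[Si](CC)(CC)CC
F7 | step 10 | 3-{(4S,5R)-4-methyl-4-(triethylsilyloxy)-5-[2-(triethylsilyloxy)ethyl]cyclopent-1-en-1-yl}prop-2-yn-1-ol | CC[Si](CC)(CC)OCC[C@@H]1C(C#CCO)=CC[C@]1(C)O[Si](CC)(CC)CC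
F8 | step 21 | (2S)-2-methoxy-7-{(1R,5S)-5-methyl-2-[(2Z)-6-methylhepta-2,5-dien-2-yl]-5-(triethylsilyloxy)cyclopent-2-en-1-yl}-5-oxoheptanoic acid | OC(=O)[C@@H](OC)CCC(=O)CC[C@@H]1C(/C(C)=C\CC=C(C)C)=CC[C@]1(C)O[Si](CC)(CC)CC
F9 | step 21 | pentafluorophenyl (2S)-2-methoxy-7-{(1R,5S)-5-methyl-2-[(2Z)-6-methylhepta-2,5-dien-2-yl]-5-(triethylsilyloxy)cyclopent-2-en-1-yl}-5-oxoheptanoate | O=C(Oc1c(F)c(F)c(F)c(F)c1F)[C@@H](OC)CCC(=O)CC[C@@H]2C(/C(C)=C\CC=C(C)C)=CC[C@]2(C)O[Si](CC)(CC)CC
F10 | step 22 | methyl (2S)-7-{(1R,5S)-5-hydroxy-5-methyl-2-[(2Z)-6-methylhepta-2,5-dien-2-yl]cyclopent-2-en-1-yl}-2-methoxy-5-oxoheptanoate | COC(=O)[C@@H](OC)CCC(=O)CC[C@@H]1C(/C(C)=C\CC=C(C)C)=CC[C@]1(C)O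
A1 | alternative 1 | cis-fused tricyclic vinylogous ester (cyclopenta-fused tetrahydrochromenone) with tert-butyldimethylsilyloxy group on ring B | CO[C@H]1CCC(=O)C2=C1O[C@@]3(C)CC[C@H](O[Si](C)(C)C(C)(C)C)[C@H]3C2
A2 | alternative 1 | (4S)-4-methoxycyclohexane-1,3-dione | CO[C@H]1CCC(=O)CC1=O
A3 | alternative 1 | tert-butyldimethyl{[(1S)-3-methylcyclopent-2-en-1-yl]oxy}silane | CC1=C[C@@H](O[Si](C)(C)C(C)(C)C)CC1
A4 | alternative 1 | (4S)-4-methoxy-2-methylidenecyclohexane-1,3-dione | CO[C@H]1CCC(=O)C(=C)C1=O
A5 | alternative 2 | cis-fused 2-[(4-methoxybenzyl)oxy]-5-methyl-6-oxabicyclo[3.2.0]heptan-7-one | O=C1[C@@H]2[C@@H](OCc3ccc(OC)cc3)CC[C@]2(C)O1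
A6 | alternative 2 | (3S)-3-[(4-methoxybenzyl)oxy]-6-oxoheptanoic acid | OC(=O)C[C@@H](OCc1ccc(OC)cc1)CCC(C)=O
A7 | alternative 3 | O-triethylsilyl ether of the target (same compound as 32) | CO[C@H]1CCC(=O)C(C[C@@H]2C(/C(C)=C\CC=C(C)C)=CC[C@]2(C)O[Si](CC)(CC)CC)=C1O
A8 | alternative 3 | open-chain δ-keto ester (same compound as 31) | COC(=O)[C@@H](OC)CCC(=O)CC[C@@H]1C(/C(C)=C\CC=C(C)C)=CC[C@]1(C)O[Si](CC)(CC)CC
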